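**Retrosynthetic overview**
1. The chalcone enone is made last by Claisen–Schmidt condensation of the ring A methyl ketone; all phenols are then freed by palladium-catalysed de-allylation under basic, acid-free conditions.
2. The C2–aryl bond (axial, trans to C4 and C6) comes from arylzinc addition to the oxane oxocarbenium ion, released from an anomeric sulfone that is made from a C2=C3 enol ether.
3. Key disconnection C4–C3′ (oxane to ring A): aromatic Claisen rearrangement of a temporary O2′–C2 aryl acetal bond that is not in the target and links the two fragments. The enabling feature is that the C4–C3′ bond lies ortho to phenol oxygen O2′ and C4 stands 1,3 to C2, the acetal-capable carbon next to ring oxygen O1. O2′–C2–C3=C4 together with C2′=C3′ is therefore the six-atom array, and the other ortho carbon C1′ is blocked by the acetyl group that later becomes the enone.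
4. Only one ring is formed, the oxane (O1, C2–C6), by asymmetric hetero-Diels–Alder reaction of the side-chain aldehyde, which sets C6. C4 is relayed from C6 (cis alcohol, cis aryl acetal, suprafacial shift), and C2 is set last.

Key step: step 8

Locants: oxane O1, C2 (4-hydroxyphenyl), C4 (ring A), C6 (arylethyl chain); ring A C1′ (acyl), C2′/C4′ (OH), C3′ (oxane), C6′ (OMe). TBS = tert-butyldimethylsilyl, Piv = pivaloyl.

Assumption: the catalyst formed from Ti(OiPr)4 and (R)-BINOL in step 3 is taken to show the same facial sense as in its additions to other aliphatic aldehydes, so (R)-BINOL is expected to give the (S)-pyranone; the configuration would be checked on 7 (Mosher ester) and (S)-BINOL used if the sense is opposite.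

**Route**

Step 1
Reactants: 1 methyl 3-(4-hydroxyphenyl)propanoate
Product: 2 methyl 3-[4-(tert-butyldimethylsilyloxy)phenyl]propanoate
Conditions: TBSCl, imidazole, DMF, rt
Reagents that add atoms: tert-butyldimethylsilyl chloride, CC(C)(C)[Si](C)(C)Cl
Why: Imidazole-promoted silyl ether formation masks the acidic phenol before the hydride and Lewis-acid steps.

Step 2
Reactants: 2 methyl 3-[4-(tert-butyldimethylsilyloxy)phenyl]propanoate
Product: 3 3-[4-(tert-butyldimethylsilyloxy)phenyl]propanal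
Conditions: iBu2AlH, CH2Cl2, −78 °C; aq. KNaC4H4O6 (potassium sodium tartrate) work-up
Reagents that add atoms: none
Why: Low-temperature partial reduction of a methyl ester stops at the tetrahedral aluminate, which releases the aldehyde on work-up.

Step 3
Reactants: 3 3-[4-(tert-butyldimethylsilyloxy)phenyl]propanal; 4 (E)-1-methoxy-3-(trimethylsilyloxy)buta-1,3-diene (Danishefsky's diene)
Product: 6 (S)-2-{2-[4-(tert-butyldimethylsilyloxy)phenyl]ethyl}-2,3-dihydro-4H-pyran-4-one, via Mukaiyama aldol adduct 5 (not isolated)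
Conditions: (R)-BINOL (20 mol %), Ti(OiPr)4 (10 mol %), 4 Å MS, Et2O, −20 °C; then CF3CO2H, CH2Cl2, 0 °C
Reagents that add atoms: none
Why: Catalytic asymmetric hetero-Diels–Alder reaction, run as Mukaiyama aldol addition then acid cyclisation with loss of methanol; the chiral complex formed from Ti(OiPr)4 and (R)-BINOL selects the aldehyde face and so sets C6 as (S), a reaction type established for 3-arylpropanals.

Step 4
Reactants: 6 (S)-2-{2-[4-(tert-butyldimethylsilyloxy)phenyl]ethyl}-2,3-dihydro-4H-pyran-4-one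
Product: 7 (2S,4R)-2-{2-[4-(tert-butyldimethylsilyloxy)phenyl]ethyl}-3,4-dihydro-2H-pyran-4-ol (2,4-cis)
Conditions: NaBH4, CeCl3·7H2O, MeOH, −78 °C
Reagents that add atoms: none
Why: Luche 1,2-reduction; axial hydride delivery on the half-chair with the side chain pseudo-equatorial should give the cis (pseudo-diequatorial) allylic alcohol, so the carbinol centre is set by C6.

Step 5
Reactants: 7 (2S,4R)-2-{2-[4-(tert-butyldimethylsilyloxy)phenyl]ethyl}-3,4-dihydro-2H-pyran-4-ol
Product: 8 tert-butyl (2S,4R)-2-{2-[4-(tert-butyldimethylsilyloxy)phenyl]ethyl}-3,4-dihydro-2H-pyran-4-yl carbonate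
Conditions: Boc2O, DMAP (cat.), Et3N, CH2Cl2, 0 °C
Reagents that add atoms: di-tert-butyl dicarbonate, CC(C)(C)OC(=O)OC(=O)OC(C)(C)C
Why: DMAP-catalysed carbonate formation turns the allylic alcohol into a leaving group that zerovalent palladium can ionise and that releases its own base (tert-butoxide).

Step 6
Reactants: 9 1-(2,4-dihydroxy-6-methoxyphenyl)ethanone
Product: 10 1-[4-(tert-butyldimethylsilyloxy)-2-hydroxy-6-methoxyphenyl]ethanone
Conditions: TBSCl (1.05 equiv), imidazole, CH2Cl2, 0 °C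
Reagents that add atoms: tert-butyldimethylsilyl chloride, CC(C)(C)[Si](C)(C)Cl
Why: Selective silyl ether formation at the free 4′-OH, because the 2′-OH is hydrogen-bonded to the acetyl carbonyl and far less reactive.

Step 7
Reactants: 8 tert-butyl (2S,4R)-2-{2-[4-(tert-butyldimethylsilyloxy)phenyl]ethyl}-3,4-dihydro-2H-pyran-4-yl carbonate; 10 1-[4-(tert-butyldimethylsilyloxy)-2-hydroxy-6-methoxyphenyl]ethanone
Product: 11 1-{2-[((2R,6S)-6-{2-[4-(tert-butyldimethylsilyloxy)phenyl]ethyl}-5,6-dihydro-2H-pyran-2-yl)oxy]-4-(tert-butyldimethylsilyloxy)-6-methoxyphenyl}ethanone (2,6-cis aryl acetal)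
Conditions: Pd2(dba)3 (5 mol %), Ph2P(CH2)4PPh2 (12 mol %), toluene, 60 °C; chromatography on Et3N-deactivated silica
Reagents that add atoms: none
Why: Tsuji–Trost-type decarboxylative allylic etherification as used for aryl 2,3-unsaturated glycosides; zerovalent palladium ionises anti to the carbonate and the phenoxide attacks the oxygen-stabilised allyl terminus C2 anti to palladium, so net retention should place the aryloxy group cis to the C6 side chain.

Step 8
Reactants: 11 1-{2-[((2R,6S)-6-{2-[4-(tert-butyldimethylsilyloxy)phenyl]ethyl}-5,6-dihydro-2H-pyran-2-yl)oxy]-4-(tert-butyldimethylsilyloxy)-6-methoxyphenyl}ethanone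
Product: 13 1-{3-[(2S,4R)-2-{2-[4-(tert-butyldimethylsilyloxy)phenyl]ethyl}-3,4-dihydro-2H-pyran-4-yl]-4-(tert-butyldimethylsilyloxy)-2-hydroxy-6-methoxyphenyl}ethanone (C-aryl glycal), via ortho-dienone 12 (not isolated)
Conditions: PhNEt2 (degassed), 170 °C, sealed tube, base-washed glassware
Reagents that add atoms: none
Why: Concerted suprafacial [3,3] aromatic Claisen rearrangement: the O2′–C2 acetal bond breaks as C3′–C4 forms through the array O2′–C2–C3=C4/C2′=C3′, giving ortho-dienone 12, which tautomerises to the acetyl-chelated phenol 13. The closest known reaction type is the thermal Claisen rearrangement of aryl 2,3-unsaturated glycosides to 3-C-aryl glycals; the ring oxygen on the carbon that loses the aryloxy group should accelerate it relative to a plain allyl aryl ether. No ring is closed; the dihydropyran ring is kept and its double bond moves to C2=C3, leaving an enol ether that is the masked C2 oxocarbenium ion needed in step 12. The new stereocentre C4 is controlled by the acetal carbon C2: the aryl group is delivered to the face that carried O2′, cis to the C6 side chain, which gives (4R). The step needs regioselectivity for C3′ and fidelity of the chirality transfer. The first is secured because C1′ carries the acetyl group, so only the C3′ dienone can aromatise; the second by the acid-free basic solvent, which suppresses ionisation of the aryl acetal.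

Step 9
Reactants: 13 1-{3-[(2S,4R)-2-{2-[4-(tert-butyldimethylsilyloxy)phenyl]ethyl}-3,4-dihydro-2H-pyran-4-yl]-4-(tert-butyldimethylsilyloxy)-2-hydroxy-6-methoxyphenyl}ethanone
Product: 14 1-{2,4-bis(allyloxy)-3-[(2S,4R)-2-{2-[4-(allyloxy)phenyl]ethyl}-3,4-dihydro-2H-pyran-4-yl]-6-methoxyphenyl}ethanone
Conditions: CsF, Cs2CO3, allyl bromide (excess), DMF, 50 °C
Reagents that add atoms: allyl bromide, C=CCBr
Why: Fluoride desilylation gives caesium phenoxides that are O-allylated in the same pot together with the 2′-OH (Williamson ether synthesis); the thermally inert silyl groups are exchanged for ethers that survive the aldol base and leave at the end without acid.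

Step 10
Reactants: 14 1-{2,4-bis(allyloxy)-3-[(2S,4R)-2-{2-[4-(allyloxy)phenyl]ethyl}-3,4-dihydro-2H-pyran-4-yl]-6-methoxyphenyl}ethanone; 15 benzenesulfinic acid (freshly liberated from its sodium salt)
Product: 16 1-{2,4-bis(allyloxy)-6-methoxy-3-[(4R,6S)-6-{2-[4-(allyloxy)phenyl]ethyl}-2-(phenylsulfonyl)oxan-4-yl]phenyl}ethanone (mixture of C2 anomers)
Conditions: PhSO2H, CH2Cl2, rt
Reagents that add atoms: none
Why: Markovnikov addition of a sulfinic acid across a cyclic enol ether (hydrogen to C3, sulfonyl sulfur to C2) gives an anomeric sulfone, a storable precursor of the C2 cation whose own C2 configuration is irrelevant.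

Step 11
Reactants: 17 4-iodophenol
Product: 18 4-iodophenyl pivalate
Conditions: PivCl, Et3N, DMAP (cat.), CH2Cl2, 0 °C
Reagents that add atoms: pivaloyl chloride, CC(C)(C)C(Cl)=O
Why: Phenol acylation; the pivalate tolerates iodine–magnesium exchange, and its electron-withdrawing effect later protects the benzylic C2–O bond from ionisation.

Step 12
Reactants: 16 1-{2,4-bis(allyloxy)-6-methoxy-3-[(4R,6S)-6-{2-[4-(allyloxy)phenyl]ethyl}-2-(phenylsulfonyl)oxan-4-yl]phenyl}ethanone; 18 4-iodophenyl pivalate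
Product: 22 4-[(2R,4R,6S)-4-(3-acetyl-2,6-bis(allyloxy)-4-methoxyphenyl)-6-{2-[4-(allyloxy)phenyl]ethyl}oxan-2-yl]phenyl pivalate, via arylmagnesium chloride 19 (not isolated), via arylzinc bromide 20 (not isolated), via oxocarbenium ion 21 (not isolated)
Conditions: 18, iPrMgCl·LiCl, THF, −20 °C; ZnBr2, −20 → 0 °C; then 16, THF, 0 °C → rt; NH4Cl work-up
Reagents that add atoms: none
Why: Lewis-acid-assisted substitution of an anomeric sulfone by an arylzinc reagent: the zinc and magnesium halides ionise the sulfone to oxocarbenium ion 21, whose C4 aryl and C6 chain are both pseudo-equatorial in the half-chair, so stereoelectronically preferred axial attack via a chair-like transition state should place the new aryl trans to both (2R), while the arylzinc spares the hindered methyl ketone and the electron-poor aryl resists Lewis-acid epimerisation.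

Step 13
Reactants: 22 4-[(2R,4R,6S)-4-(3-acetyl-2,6-bis(allyloxy)-4-methoxyphenyl)-6-{2-[4-(allyloxy)phenyl]ethyl}oxan-2-yl]phenyl pivalate; 23 4-(allyloxy)benzaldehyde
Product: 24 (E)-1-{2,4-bis(allyloxy)-3-[(2R,4R,6S)-6-{2-[4-(allyloxy)phenyl]ethyl}-2-(4-hydroxyphenyl)oxan-4-yl]-6-methoxyphenyl}-3-[4-(allyloxy)phenyl]prop-2-en-1-one
Conditions: KOH (50 % aq.), EtOH, rt; NH4Cl work-up
Reagents that add atoms: none
Why: Claisen–Schmidt condensation (aldol addition, then E1cB dehydration to the conjugated E-enone) of a fully O-alkylated acetophenone with a non-enolisable aldehyde; the aryl pivalate is saponified in the same pot and the base leaves the oxane stereocentres untouched.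

Step 14
Reactants: 24 (E)-1-{2,4-bis(allyloxy)-3-[(2R,4R,6S)-6-{2-[4-(allyloxy)phenyl]ethyl}-2-(4-hydroxyphenyl)oxan-4-yl]-6-methoxyphenyl}-3-[4-(allyloxy)phenyl]prop-2-en-1-one
Product: 25 (E)-1-{2,4-dihydroxy-3-[(2R,4R,6S)-2-(4-hydroxyphenyl)-6-[2-(4-hydroxyphenyl)ethyl]oxan-4-yl]-6-methoxyphenyl}-3-(4-hydroxyphenyl)prop-2-en-1-one (CNP0215517.2)
Conditions: Pd(PPh3)4 (cat.), K2CO3, MeOH–THF, rt, short reaction time; pH 7 buffer work-up
Reagents that add atoms: none
Why: Palladium-catalysed de-allylation of aryl allyl ethers (allyl-palladium formation by zerovalent palladium, capture by methoxide) removes all four allyl groups under basic conditions, avoiding the acid that could open and re-close the benzylic C2–O bond once the para-hydroxyl is free, and without reducing the enone.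

**Compound list**
1 | methyl 3-(4-hydroxyphenyl)propanoate | COC(=O)CCc1ccc(O)cc1 | starting material
2 | methyl 3-[4-(tert-butyldimethylsilyloxy)phenyl]propanoate | COC(=O)CCc1ccc(O[Si](C)(C)C(C)(C)C)cc1 | intermediate
3 | 3-[4-(tert-butyldimethylsilyloxy)phenyl]propanal | O=CCCc1ccc(O[Si](C)(C)C(C)(C)C)cc1 | intermediate
4 | (E)-1-methoxy-3-(trimethylsilyloxy)buta-1,3-diene (Danishefsky's diene) | CO/C=C/C(=C)O[Si](C)(C)C | starting material
5 | Mukaiyama aldol adduct, (S,E)-7-[4-(tert-butyldimethylsilyloxy)phenyl]-1-methoxy-5-(trimethylsilyloxy)hept-1-en-3-one | CO/C=C/C(=O)C[C@H](CCc1ccc(O[Si](C)(C)C(C)(C)C)cc1)O[Si](C)(C)C | intermediate (not isolated)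
6 | (S)-2-{2-[4-(tert-butyldimethylsilyloxy)phenyl]ethyl}-2,3-dihydro-4H-pyran-4-one | CC(C)(C)[Si](C)(C)Oc1ccc(CC[C@H]2CC(=O)C=CO2)cc1 | intermediate
7 | (2S,4R)-2-{2-[4-(tert-butyldimethylsilyloxy)phenyl]ethyl}-3,4-dihydro-2H-pyran-4-ol (cis) | CC(C)(C)[Si](C)(C)Oc1ccc(CC[C@H]2C[C@@H](O)C=CO2)cc1 | intermediate
8 | tert-butyl (2S,4R)-2-{2-[4-(tert-butyldimethylsilyloxy)phenyl]ethyl}-3,4-dihydro-2H-pyran-4-yl carbonate | CC(C)(C)[Si](C)(C)Oc1ccc(CC[C@H]2C[C@@H](OC(=O)OC(C)(C)C)C=CO2)cc1 | intermediate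
9 | 1-(2,4-dihydroxy-6-methoxyphenyl)ethanone | CC(=O)c1c(O)cc(O)cc1OC | starting material
10 | 1-[4-(tert-butyldimethylsilyloxy)-2-hydroxy-6-methoxyphenyl]ethanone | CC(=O)c1c(O)cc(O[Si](C)(C)C(C)(C)C)cc1OC | intermediate
11 | 1-{2-[((2R,6S)-6-{2-[4-(tert-butyldimethylsilyloxy)phenyl]ethyl}-5,6-dihydro-2H-pyran-2-yl)oxy]-4-(tert-butyldimethylsilyloxy)-6-methoxyphenyl}ethanone (2,6-cis aryl acetal) | CC(=O)c1c(O[C@@H]2C=CC[C@H](CCc3ccc(O[Si](C)(C)C(C)(C)C)cc3)O2)cc(O[Si](C)(C)C(C)(C)C)cc1OC | intermediate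
12 | ortho-dienone tautomer of 13: 2-acetyl-3-methoxy-5-(tert-butyldimethylsilyloxy)cyclohexa-2,4-dien-1-one carrying at C6 the cis-2,4-disubstituted dihydropyranyl group of 13 (C6 of the dienone undefined) | CC(=O)C1=C(OC)C=C(O[Si](C)(C)C(C)(C)C)C([C@@H]2C[C@H](CCc3ccc(O[Si](C)(C)C(C)(C)C)cc3)OC=C2)C1=O | intermediate (not isolated)
13 | 1-{3-[(2S,4R)-2-{2-[4-(tert-butyldimethylsilyloxy)phenyl]ethyl}-3,4-dihydro-2H-pyran-4-yl]-4-(tert-butyldimethylsilyloxy)-2-hydroxy-6-methoxyphenyl}ethanone (2,4-cis) | CC(=O)c1c(O)c([C@@H]2C[C@H](CCc3ccc(O[Si](C)(C)C(C)(C)C)cc3)OC=C2)c(O[Si](C)(C)C(C)(C)C)cc1OC | intermediate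
14 | 1-{2,4-bis(allyloxy)-3-[(2S,4R)-2-{2-[4-(allyloxy)phenyl]ethyl}-3,4-dihydro-2H-pyran-4-yl]-6-methoxyphenyl}ethanone | CC(=O)c1c(OCC=C)c([C@@H]2C[C@H](CCc3ccc(OCC=C)cc3)OC=C2)c(OCC=C)cc1OC | intermediate
15 | benzenesulfinic acid | OS(=O)c1ccccc1 | starting material
16 | 1-{2,4-bis(allyloxy)-6-methoxy-3-[(4R,6S)-6-{2-[4-(allyloxy)phenyl]ethyl}-2-(phenylsulfonyl)oxan-4-yl]phenyl}ethanone (C2 anomers) | CC(=O)c1c(OCC=C)c([C@@H]2C[C@H](CCc3ccc(OCC=C)cc3)OC(S(=O)(=O)c3ccccc3)C2)c(OCC=C)cc1OC | intermediate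
17 | 4-iodophenol | Oc1ccc(I)cc1 | starting material
18 | 4-iodophenyl pivalate | CC(C)(C)C(=O)Oc1ccc(I)cc1 | intermediate
19 | [4-(pivaloyloxy)phenyl]magnesium chloride (LiCl complex) | CC(C)(C)C(=O)Oc1ccc([Mg]Cl)cc1 | intermediate (not isolated)
20 | [4-(pivaloyloxy)phenyl]zinc bromide | CC(C)(C)C(=O)Oc1ccc([Zn]Br)cc1 | intermediate (not isolated)
21 | oxane oxocarbenium ion (O1=C2 cation; C4 aryl and C6 chain cis) formed from 16 by loss of benzenesulfinate | CC(=O)c1c(OCC=C)c([C@@H]2C[C@H](CCc3ccc(OCC=C)cc3)[O+]=CC2)c(OCC=C)cc1OC | intermediate (not isolated)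
22 | 4-[(2R,4R,6S)-4-(3-acetyl-2,6-bis(allyloxy)-4-methoxyphenyl)-6-{2-[4-(allyloxy)phenyl]ethyl}oxan-2-yl]phenyl pivalate | CC(=O)c1c(OCC=C)c([C@@H]2C[C@H](CCc3ccc(OCC=C)cc3)O[C@@H](c3ccc(OC(=O)C(C)(C)C)cc3)C2)c(OCC=C)cc1OC | intermediate
23 | 4-(allyloxy)benzaldehyde | C=CCOc1ccc(C=O)cc1 | starting material
24 | (E)-1-{2,4-bis(allyloxy)-3-[(2R,4R,6S)-6-{2-[4-(allyloxy)phenyl]ethyl}-2-(4-hydroxyphenyl)oxan-4-yl]-6-methoxyphenyl}-3-[4-(allyloxy)phenyl]prop-2-en-1-one | C=CCOc1ccc(/C=C/C(=O)c2c(OCC=C)c([C@@H]3C[C@H](CCc4ccc(OCC=C)cc4)O[C@@H](c4ccc(O)cc4)C3)c(OCC=C)cc2OC)cc1 | intermediate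
25 | (E)-1-{2,4-dihydroxy-3-[(2R,4R,6S)-2-(4-hydroxyphenyl)-6-[2-(4-hydroxyphenyl)ethyl]oxan-4-yl]-6-methoxyphenyl}-3-(4-hydroxyphenyl)prop-2-en-1-one | COc1cc(O)c([C@@H]2C[C@H](CCc3ccc(O)cc3)O[C@@H](c3ccc(O)cc3)C2)c(O)c1C(=O)/C=C/c1ccc(O)cc1 | target

**Step count and risks**

Total step count: 14. Longest linear sequence: 12 steps (1–5, 7–10, 12–14).

Steps most likely to fail:

Step 8. At 170 °C the aryl acetal may ionise and recombine before the sigmatropic shift. Anomerisation to the trans acetal would deliver the aryl group to the opposite face of C4, and aryl migration to C2 is also possible. The freed 2′-OH may in addition close onto the new enol ether. The fallback makes the C4–aryl bond by carbonyl addition and sets C4 by hydrogenation; it sets out from 6 and comes back at 22. 5-Methoxyresorcinol is protected (MOMCl, iPr2NEt) as 1-methoxy-3,5-bis(methoxymethoxy)benzene F1, which is lithiated between the two acetal groups (n-BuLi, THF, 0 °C) and added to the ketone of 6 to give the tertiary allylic alcohol F2. Pyridinium chlorochromate (C5H5NH[CrO3Cl]) effects oxidative allylic transposition to the 4-aryl-5,6-dihydropyran-2-one F3. Hydrogenation (H2, Pd/C, EtOAc) anti to the C6 side chain should give the cis-4,6-disubstituted lactone F4. iBu2AlH at −78 °C gives the lactol F5, and PhSO2H/CaCl2 the sulfone F6. Arylzinc 20 is added as in step 12 to give the 2,6-trans oxane F7. HCl/MeOH removes the acetal and silyl groups (the electron-poor 2-aryl group keeps C2 configurationally stable), giving the triphenol F8. C-acetylation with AcOH/BF3·OEt2 at either of the two equivalent ring A positions between OH and OMe gives the acetophenone F9, and allyl bromide/Cs2CO3 in DMF returns to 22.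

Step 7. The hindered, hydrogen-bonded phenoxide may capture the allyl-palladium intermediate slowly, which allows palladium–palladium exchange and erodes the retention (cis) pathway. The fallback sets out from 7 and comes back at 11. Acid-catalysed allylic transposition with water (pyridinium p-toluenesulfonate, aqueous THF, Ferrier-type) gives the lactol 6-{2-[4-(tert-butyldimethylsilyloxy)phenyl]ethyl}-5,6-dihydro-2H-pyran-2-ol F10, mainly the anomer with axial OH trans to the side chain. Mitsunobu coupling with phenol 10 (PPh3, diisopropyl azodicarboxylate, toluene, 0 °C) inverts the anomeric centre and gives the cis aryl acetal 11.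

Step 12. Axial selectivity in the aryl transfer may be lost, or Lewis-acid-induced opening and re-closure of the new benzylic ether may epimerise C2 after the addition. The fallback sets out from 14 and comes back at 22. Dry HCl in Et2O at −40 °C adds across the enol ether to give the 2-chloro-oxane F11. Nickel-catalysed Negishi coupling of F11 with arylzinc 20 (NiCl2·MeOCH2CH2OMe, a pyridine-bis(oxazoline) ligand, DMA/THF, rt) proceeds through the anomeric radical, whose capture at nickel along the axial direction should again give the 2,6-trans product 22, without a free oxocarbenium ion or a strong Lewis acid.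

Further compounds
F1 | step 8 | 1-methoxy-3,5-bis(methoxymethoxy)benzene | COCOc1cc(OC)cc(OCOC)c1
F2 | step 8 | (2S)-4-[4-methoxy-2,6-bis(methoxymethoxy)phenyl]-2-{2-[4-(tert-butyldimethylsilyloxy)phenyl]ethyl}-3,4-dihydro-2H-pyran-4-ol (C4 epimers) | COCOc1cc(OC)cc(OCOC)c1C2(O)C[C@H](CCc3ccc(O[Si](C)(C)C(C)(C)C)cc3)OC=C2
F3 | step 8 | (S)-4-[4-methoxy-2,6-bis(methoxymethoxy)phenyl]-6-{2-[4-(tert-butyldimethylsilyloxy)phenyl]ethyl}-5,6-dihydro-2H-pyran-2-one | COCOc1cc(OC)cc(OCOC)c1C2=CC(=O)O[C@@H](CCc3ccc(O[Si](C)(C)C(C)(C)C)cc3)C2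
F4 | step 8 | cis-4-[4-methoxy-2,6-bis(methoxymethoxy)phenyl]-6-{2-[4-(tert-butyldimethylsilyloxy)phenyl]ethyl}oxan-2-one | COCOc1cc(OC)cc(OCOC)c1[C@H]2CC(=O)O[C@@H](CCc3ccc(O[Si](C)(C)C(C)(C)C)cc3)C2
F5 | step 8 | cis-4-[4-methoxy-2,6-bis(methoxymethoxy)phenyl]-6-{2-[4-(tert-butyldimethylsilyloxy)phenyl]ethyl}oxan-2-ol (anomers) | COCOc1cc(OC)cc(OCOC)c1[C@H]2CC(O)O[C@@H](CCc3ccc(O[Si](C)(C)C(C)(C)C)cc3)C2
F6 | step 8 | cis-4-[4-methoxy-2,6-bis(methoxymethoxy)phenyl]-6-{2-[4-(tert-butyldimethylsilyloxy)phenyl]ethyl}-2-(phenylsulfonyl)oxane (anomers) | COCOc1cc(OC)cc(OCOC)c1[C@H]2CC(S(=O)(=O)c3ccccc3)O[C@@H](CCc3ccc(O[Si](C)(C)C(C)(C)C)cc3)C2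
F7 | step 8 | 4-[(2R,4R,6S)-4-[4-methoxy-2,6-bis(methoxymethoxy)phenyl]-6-{2-[4-(tert-butyldimethylsilyloxy)phenyl]ethyl}oxan-2-yl]phenyl pivalate | COCOc1cc(OC)cc(OCOC)c1[C@H]2C[C@H](c3ccc(OC(=O)C(C)(C)C)cc3)O[C@@H](CCc3ccc(O[Si](C)(C)C(C)(C)C)cc3)C2
F8 | step 8 | 4-[(2R,4R,6S)-4-(2,6-dihydroxy-4-methoxyphenyl)-6-[2-(4-hydroxyphenyl)ethyl]oxan-2-yl]phenyl pivalate | Oc1cc(OC)cc(O)c1[C@H]2C[C@H](c3ccc(OC(=O)C(C)(C)C)cc3)O[C@@H](CCc3ccc(O)cc3)C2
F9 | step 8 | 4-[(2R,4R,6S)-4-(3-acetyl-2,6-dihydroxy-4-methoxyphenyl)-6-[2-(4-hydroxyphenyl)ethyl]oxan-2-yl]phenyl pivalate | CC(=O)c1c(O)c([C@H]2C[C@H](c3ccc(OC(=O)C(C)(C)C)cc3)O[C@@H](CCc3ccc(O)cc3)C2)c(O)cc1OC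
F10 | step 7 | (6S)-6-{2-[4-(tert-butyldimethylsilyloxy)phenyl]ethyl}-5,6-dihydro-2H-pyran-2-ol (anomers) | CC(C)(C)[Si](C)(C)Oc1ccc(CC[C@H]2CC=CC(O)O2)cc1
F11 | step 12 | 1-{2,4-bis(allyloxy)-3-[(4R,6S)-6-{2-[4-(allyloxy)phenyl]ethyl}-2-chlorooxan-4-yl]-6-methoxyphenyl}ethanone (anomers) | CC(=O)c1c(OCC=C)c([C@@H]2C[C@H](CCc3ccc(OCC=C)cc3)OC(Cl)C2)c(OCC=C)cc1OC
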